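**Plan**

1. Numbering used below: C1–C3 = 1-hydroxypropyl chain (C3 carbinol); ring A (piperidine) = N, C4–C8; ring B (azepane) = N, C8, C9, C13, C14, C15, C16; ring C (cyclopentane) = C9, C10 (Me), C11 (OH), C12 (spiro), C13 (OH); ring D = the 4-methoxy-3-methylbutenolide spiro-fused at C12.
2. Retrosynthetic cuts, in this order: C11–C12 (ring C), C12–C13 (butenolide anion + ring B ketone), N–C4 and N–C16 (double reductive amination), C13–C14 (Grignard addition to a γ-lactone), C8–C9 (Mannich addition to an N-sulfinyl imine), C4–C5 (Weinreb ketone synthesis).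
3. Forward: the C1–C8 chain is built, C8–C9 is joined (Mannich), C14–C16 are added, rings A and B close in one pot, ring D is attached at C13, ring C is closed last at C11–C12, then C11 is adjusted by oxidation and directed reduction and the protecting groups are removed.
4. Feature that makes the ring C closure possible: C12 is the γ-carbon (C5) of a butenolide, hence a latent 2-silyloxyfuran nucleophile, and C11 is an aldehyde carbon held three atoms away through C13–C9–C10 on ring B. One 5-exo attack therefore creates ring C and the spiro quaternary centre; the trans ring B/ring C junction holds the C13 silyloxy group axial and directs the furan.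
5. Stereochemistry: C3 from methyl (R)-2-hydroxybutanoate; C10 from (S)-4-methyldihydrofuran-2(3H)-one; C8 from the (S)-tert-butanesulfinyl group; C9 by reaction trans to the lactone methyl; C4 by axial hydride delivery to the cyclic iminium ion (cis-2,6); C13 by attack anti to the C9 branch; C12 in the key step; C11 by hydroxyl-directed reduction.

Key step: step 13

Remark (assumption): (S)-4-methyldihydrofuran-2(3H)-one, 4-methoxy-3-methylfuran-2(5H)-one and the two Grignard solutions are taken as purchasable; compounds 20 and 21 are carried as both epimers at C12, which becomes planar in step 13.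

**Route**

Step 1
Reactants: 1 methyl (R)-2-hydroxybutanoate
Product: 2 methyl (R)-2-(benzyloxy)butanoate
Conditions: benzyl 2,2,2-trichloroacetimidate, TfOH (cat.), cyclohexane/CH2Cl2, rt
Reagents that add atoms: benzyl 2,2,2-trichloroacetimidate, N=C(OCc1ccccc1)C(Cl)(Cl)Cl
Why: Acid-catalysed O-benzylation with the trichloroacetimidate protects the C3 hydroxyl without base, so the chiral-pool α-stereocentre (C3, R) is not touched.

Step 2
Reactants: 2 methyl (R)-2-(benzyloxy)butanoate
Product: 3 (R)-2-(benzyloxy)-N-methoxy-N-methylbutanamide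
Conditions: MeNH(OMe)·HCl, iPrMgCl, THF, −20 °C
Reagents that add atoms: N,O-dimethylhydroxylamine hydrochloride, CNOC.Cl
Why: Weinreb amide formation from the ester with the chloromagnesium amide of N,O-dimethylhydroxylamine proceeds at low temperature without enolising the α-alkoxy centre.

Step 3
Reactants: 3 (R)-2-(benzyloxy)-N-methoxy-N-methylbutanamide; 4 pent-4-en-1-ylmagnesium bromide
Product: 5 (R)-3-(benzyloxy)non-8-en-4-one
Conditions: THF, 0 °C
Reagents that add atoms: none
Why: Weinreb ketone synthesis: the chelated tetrahedral intermediate stops the Grignard addition at the ketone stage and forms the C4–C5 bond.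

Step 4
Reactants: 5 (R)-3-(benzyloxy)non-8-en-4-one
Product: 6 2-[(1R)-1-(benzyloxy)propyl]-2-(pent-4-en-1-yl)-1,3-dioxolane
Conditions: Me3SiOCH2CH2OSiMe3, Me3SiOTf (cat.), CH2Cl2, −78 → −20 °C
Reagents that add atoms: 1,2-bis(trimethylsilyloxy)ethane, C[Si](C)(C)OCCO[Si](C)(C)C
Why: Aprotic silyl-transfer ketalisation masks the C4 ketone for the enolate chemistry of step 7 without epimerising C3.

Step 5
Reactants: 6 2-[(1R)-1-(benzyloxy)propyl]-2-(pent-4-en-1-yl)-1,3-dioxolane
Product: 7 4-{2-[(1R)-1-(benzyloxy)propyl]-1,3-dioxolan-2-yl}butanal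
Conditions: O3, CH2Cl2, −78 °C; then PPh3
Reagents that add atoms: ozone, [O-][O+]=O
Why: Ozonolysis with reductive work-up cleaves the terminal alkene to the C8 aldehyde.

Step 6
Reactants: 7 4-{2-[(1R)-1-(benzyloxy)propyl]-1,3-dioxolan-2-yl}butanal; 8 (S)-2-methylpropane-2-sulfinamide
Product: 9 (S)-N-[(1E)-4-{2-[(1R)-1-(benzyloxy)propyl]-1,3-dioxolan-2-yl}butylidene]-2-methylpropane-2-sulfinamide
Conditions: CuSO4, CH2Cl2, rt
Reagents that add atoms: none
Why: Dehydrating condensation of the aldehyde with the sulfinamide gives the (E)-N-sulfinyl aldimine, which carries the future ring nitrogen and the controller for C8.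

Step 7
Reactants: 9 (S)-N-[(1E)-4-{2-[(1R)-1-(benzyloxy)propyl]-1,3-dioxolan-2-yl}butylidene]-2-methylpropane-2-sulfinamide; 10 (S)-4-methyldihydrofuran-2(3H)-one
Product: 11 (S)-N-[(1S)-4-{2-[(1R)-1-(benzyloxy)propyl]-1,3-dioxolan-2-yl}-1-[(3R,4S)-4-methyl-2-oxotetrahydrofuran-3-yl]butyl]-2-methylpropane-2-sulfinamide
Conditions: 10, LiN(iPr)2, THF, −78 °C; ClTi(OiPr)3; then 9, −78 °C
Reagents that add atoms: none
Why: Mannich addition of the titanium lactone enolate to the N-sulfinyl imine through a closed six-membered chair transition state (Ti on the imine nitrogen and the sulfinyl oxygen): attack on the imine face away from the tert-butyl group sets C8 (S), and the enolate reacts on its face trans to the C10 methyl group, which sets C9 (R) and gives the syn arrangement usual for ester E(O)-enolates in this reaction.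

Step 8
Reactants: 11 (the Mannich lactone); 12 [2-(1,3-dioxan-2-yl)ethyl]magnesium bromide
Product: 13 (S)-N-[(4S,5R)-1-{2-[(1R)-1-(benzyloxy)propyl]-1,3-dioxolan-2-yl}-8-(1,3-dioxan-2-yl)-5-[(2S)-1-hydroxypropan-2-yl]-6-oxooctan-4-yl]-2-methylpropane-2-sulfinamide
Conditions: 12 (3 equiv), THF, −78 °C
Reagents that add atoms: none
Why: Single Grignard addition to a γ-lactone: after N–H deprotonation by the first equivalent, the tetrahedral magnesium lactolate is stable at low temperature and opens to the hydroxy ketone only on work-up, which forms the C13–C14 bond.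

Step 9
Reactants: 13 (the N-sulfinyl amino hydroxy ketone)
Product: 16 (4R,10R,10aS)-4-[(1R)-1-(benzyloxy)propyl]-10-[(2S)-1-hydroxypropan-2-yl]perhydropyrido[1,2-a]azepin-9-one, via amino diketo aldehyde hydrochloride 14 (not isolated), via piperidine keto aldehyde 15 (not isolated)
Conditions: 3 M HCl, THF, rt; evaporate; NaBH(OAc)3, NaOAc, ClCH2CH2Cl, rt
Reagents that add atoms: none
Why: Acid removes the sulfinyl group and both acetals, and a double reductive amination (amine onto the C4 ketone, then onto the C16 aldehyde) closes rings A and B; hydride adds axially to the cyclic iminium ion with the C8 substituent equatorial, which gives the cis-2,6-piperidine (C4, R), while the C13 carbonyl is shielded as a hemiketal with the C11 hydroxyl.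

Step 10
Reactants: 16 (the bicyclic amino ketone alcohol)
Product: 17 (4R,10R,10aS)-4-[(1R)-1-(benzyloxy)propyl]-10-[(2S)-1-(triethylsilyloxy)propan-2-yl]perhydropyrido[1,2-a]azepin-9-one
Conditions: Et3SiCl, imidazole, CH2Cl2, 0 °C
Reagents that add atoms: chlorotriethylsilane, CC[Si](Cl)(CC)CC
Why: Selective silylation of the primary hydroxyl releases the C13 ketone from its hemiketal form and installs a group that step 12 can oxidise directly.

Step 11
Reactants: 17 (the silyl-protected bicyclic ketone); 18 4-methoxy-3-methylfuran-2(5H)-one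
Product: 20 (4R,9S,10R,10aS)-4-[(1R)-1-(benzyloxy)propyl]-9-(3-methoxy-4-methyl-5-oxo-2,5-dihydrofuran-2-yl)-9-(triethylsilyloxy)-10-[(2S)-1-(triethylsilyloxy)propan-2-yl]perhydropyrido[1,2-a]azepine, via lithium alkoxide 19 (not isolated)
Conditions: 18, LiN(iPr)2, THF, −78 °C; add 17; then Et3SiOTf, −78 → −20 °C
Reagents that add atoms: triethylsilyl trifluoromethanesulfonate, CC[Si](CC)(CC)OS(=O)(=O)C(F)(F)F
Why: Vinylogous aldol addition of the lithium dienolate of the butenolide (reacting at C5) to the ring B ketone from the face anti to the C9 branch and C7 sets C13 (S), and silylation of the aldolate in the flask blocks retro-aldol and installs the axial control group for step 13.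

Step 12
Reactants: 20 (the bis-silyl tetronate adduct)
Product: 21 (2S)-2-[(4R,9S,10R,10aS)-4-[(1R)-1-(benzyloxy)propyl]-9-(3-methoxy-4-methyl-5-oxo-2,5-dihydrofuran-2-yl)-9-(triethylsilyloxy)perhydropyrido[1,2-a]azepin-10-yl]propanal
Conditions: (COCl)2, DMSO, CH2Cl2, −78 → −40 °C; then Et3N
Reagents that add atoms: none
Why: Swern oxidation converts a primary triethylsilyl ether directly into the aldehyde while the hindered tertiary silyl ether survives, so C11 is unmasked without a separate deprotection.

Step 13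
Reactants: 21 (the C11 aldehyde)
Product: 23 C3-O-benzyl C11-O-trimethylsilyl C13-O-triethylsilyl derivative of 11-epi-27 (11R), via 2-silyloxyfuran 22 (not isolated)
Conditions: Me3SiOTf (3 equiv), Et3N (4 equiv), CH2Cl2, −78 → −20 °C
Reagents that add atoms: trimethylsilyl trifluoromethanesulfonate, C[Si](C)(C)OS(=O)(=O)C(F)(F)F
Why: Me3SiOTf/Et3N turns ring D into its 2-silyloxyfuran 22 (soft enolisation at C12–H), and further Me3SiOTf activates the C11 aldehyde so that furan C5 (C12) attacks it, the silyl group ending on O11. The closest known reaction type is the silyl-triflate-promoted vinylogous Mukaiyama aldol of 2-silyloxyfurans, run here in the one-pot enol-silane-formation/aldol mode. Ring C closes in the 5-(enolexo)-exo-trig mode through the C13–C9–C10 chain that sits on ring B. C12 is controlled by the C13 silyloxy group: ring B can be trans-fused to the forming ring only with C8 and C14 equatorial, which leaves the silyloxy group axial, so the methoxy-bearing C4 edge of the planar furan turns to the C14 face and O1 ends cis to O13 (12S). C11 should form mainly with its silyloxy group eclipsing the small O1 edge (11R, cis to O13); this is accepted because C11 is re-set in steps 15 and 16. The step needs enolisation of the butenolide in preference to the α-branched aldehyde (the vinylogous carbonate carbonyl is the more basic site and loss of its γ-proton gives an aromatic furan) and face selectivity at C12, both supported by the bulky axial silyl ether, which also prevents lactol formation and retro-aldol.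

Step 14
Reactants: 23 (the bis-silyl spiro compound)
Product: 24 C3-O-benzyl ether of 11-epi-27 (11R diol)
Conditions: HF·pyridine, THF, 0 °C → rt
Reagents that add atoms: none
Why: Fluoride cleaves both silyl ethers under mildly acidic conditions, which avoid base-induced retro-aldol at C11–C12 or C12–C13.

Step 15
Reactants: 24 (the 11-epi diol)
Product: 25 C3-O-benzyl ether of 11-dehydro-27 (C11 ketone with free C13 hydroxyl)
Conditions: Dess–Martin periodinane, CH2Cl2, 0 °C
Reagents that add atoms: none
Why: Dess–Martin oxidation of the secondary C11 alcohol (the tertiary C13 alcohol is inert) removes the unwanted C11 configuration under non-basic conditions; C10 stays in its stable equatorial arrangement trans to C8.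

Step 16
Reactants: 25 (the β-hydroxy ketone)
Product: 26 C3-O-benzyl ether of 27
Conditions: Me4NBH(OAc)3, AcOH/MeCN, −20 °C
Reagents that add atoms: none
Why: Evans–Saksena reduction: the acetoxyborohydride exchanges onto the axial C13 hydroxyl and delivers hydride intramolecularly to the C11 carbonyl from the O13 face, which should give the trans-1,3-diol (C11, S).

Step 17
Reactants: 26 (the benzyl ether)
Product: 27 CNP0267781.1
Conditions: H2 (1 atm), Pd(OH)2/C, AcOH, MeOH, rt
Reagents that add atoms: none
Why: Hydrogenolysis removes the benzyl ether; the tetrasubstituted vinylogous-carbonate alkene of ring D should resist hydrogenation.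

**Compound list**

1 | methyl (R)-2-hydroxybutanoate | CC[C@@H](O)C(=O)OC | starting material
2 | methyl (R)-2-(benzyloxy)butanoate | CC[C@@H](OCc1ccccc1)C(=O)OC | intermediate
3 | (R)-2-(benzyloxy)-N-methoxy-N-methylbutanamide | CC[C@@H](OCc1ccccc1)C(=O)N(C)OC | intermediate
4 | pent-4-en-1-ylmagnesium bromide | C=CCCC[Mg]Br | starting material
5 | (R)-3-(benzyloxy)non-8-en-4-one | CC[C@@H](OCc1ccccc1)C(=O)CCCC=C | intermediate
6 | 2-[(1R)-1-(benzyloxy)propyl]-2-(pent-4-en-1-yl)-1,3-dioxolane | CC[C@@H](OCc1ccccc1)C1(CCCC=C)OCCO1 | intermediate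
7 | 4-{2-[(1R)-1-(benzyloxy)propyl]-1,3-dioxolan-2-yl}butanal | CC[C@@H](OCc1ccccc1)C1(CCCC=O)OCCO1 | intermediate
8 | (S)-2-methylpropane-2-sulfinamide | CC(C)(C)[S@](=O)N | starting material
9 | (S)-N-[(1E)-4-{2-[(1R)-1-(benzyloxy)propyl]-1,3-dioxolan-2-yl}butylidene]-2-methylpropane-2-sulfinamide | CC[C@@H](OCc1ccccc1)C1(CCC/C=N/[S@@](=O)C(C)(C)C)OCCO1 | intermediate
10 | (S)-4-methyldihydrofuran-2(3H)-one | O=C1C[C@H](C)CO1 | starting material
11 | (S)-N-[(1S)-4-{2-[(1R)-1-(benzyloxy)propyl]-1,3-dioxolan-2-yl}-1-[(3R,4S)-4-methyl-2-oxotetrahydrofuran-3-yl]butyl]-2-methylpropane-2-sulfinamide | CC[C@@H](OCc1ccccc1)C1(OCCO1)CCC[C@H](N[S@@](=O)C(C)(C)C)[C@H]2[C@H](C)COC2=O | intermediate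
12 | [2-(1,3-dioxan-2-yl)ethyl]magnesium bromide | Br[Mg]CCC1OCCCO1 | starting material
13 | (S)-N-[(4S,5R)-1-{2-[(1R)-1-(benzyloxy)propyl]-1,3-dioxolan-2-yl}-8-(1,3-dioxan-2-yl)-5-[(2S)-1-hydroxypropan-2-yl]-6-oxooctan-4-yl]-2-methylpropane-2-sulfinamide (in equilibrium with its cyclic hemiketal) | CC[C@@H](OCc1ccccc1)C1(OCCO1)CCC[C@H](N[S@@](=O)C(C)(C)C)[C@@H]([C@H](C)CO)C(=O)CCC1OCCCO1 | intermediate
14 | amino diketo aldehyde hydrochloride: 13 without the sulfinyl group and both acetals (free C8 amine, C4 ketone, C13 ketone, C16 aldehyde, C11 hydroxyl) | CC[C@@H](OCc1ccccc1)C(=O)CCC[C@H](N)[C@@H]([C@H](C)CO)C(=O)CCC=O.Cl | intermediate (not isolated)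
15 | piperidine keto aldehyde: cis-2,6-disubstituted piperidine (ring A closed, N–H) carrying the C13 ketone and C16 aldehyde | CC[C@@H](OCc1ccccc1)[C@H]1CCC[C@H](N1)[C@@H]([C@H](C)CO)C(=O)CCC=O | intermediate (not isolated)
16 | (4R,10R,10aS)-4-[(1R)-1-(benzyloxy)propyl]-10-[(2S)-1-hydroxypropan-2-yl]perhydropyrido[1,2-a]azepin-9-one | CC[C@@H](OCc1ccccc1)[C@H]1CCC[C@H]2[C@@H]([C@H](C)CO)C(=O)CCCN12 | intermediate
17 | (4R,10R,10aS)-4-[(1R)-1-(benzyloxy)propyl]-10-[(2S)-1-(triethylsilyloxy)propan-2-yl]perhydropyrido[1,2-a]azepin-9-one | CC[C@@H](OCc1ccccc1)[C@H]1CCC[C@H]2[C@@H]([C@H](C)CO[Si](CC)(CC)CC)C(=O)CCCN12 | intermediate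
18 | 4-methoxy-3-methylfuran-2(5H)-one | COC1=C(C)C(=O)OC1 | starting material
19 | lithium alkoxide of the tetronate adduct (C13–OLi, both C12 epimers) | CC[C@@H](OCc1ccccc1)[C@H]1CCC[C@H]2[C@@H]([C@H](C)CO[Si](CC)(CC)CC)[C@]([O-])(C3OC(=O)C(C)=C3OC)CCCN12.[Li+] | intermediate (not isolated)
20 | (4R,9S,10R,10aS)-4-[(1R)-1-(benzyloxy)propyl]-9-(3-methoxy-4-methyl-5-oxo-2,5-dihydrofuran-2-yl)-9-(triethylsilyloxy)-10-[(2S)-1-(triethylsilyloxy)propan-2-yl]perhydropyrido[1,2-a]azepine (both C12 epimers) | CC[C@@H](OCc1ccccc1)[C@H]1CCC[C@H]2[C@@H]([C@H](C)CO[Si](CC)(CC)CC)[C@](O[Si](CC)(CC)CC)(C3OC(=O)C(C)=C3OC)CCCN12 | intermediate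
21 | (2S)-2-[(4R,9S,10R,10aS)-4-[(1R)-1-(benzyloxy)propyl]-9-(3-methoxy-4-methyl-5-oxo-2,5-dihydrofuran-2-yl)-9-(triethylsilyloxy)perhydropyrido[1,2-a]azepin-10-yl]propanal (both C12 epimers) | CC[C@@H](OCc1ccccc1)[C@H]1CCC[C@H]2[C@@H]([C@H](C)C=O)[C@](O[Si](CC)(CC)CC)(C3OC(=O)C(C)=C3OC)CCCN12 | intermediate
22 | 2-(trimethylsilyloxy)furan form of 21 (ring D aromatised, C12 planar) | CC[C@@H](OCc1ccccc1)[C@H]1CCC[C@H]2[C@@H]([C@H](C)C=O)[C@](O[Si](CC)(CC)CC)(c3oc(O[Si](C)(C)C)c(C)c3OC)CCCN12 | intermediate (not isolated)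
23 | C3-O-benzyl C11-O-trimethylsilyl C13-O-triethylsilyl derivative of 11-epi-27 (11R, 12S; rings A–D complete) | CC[C@@H](OCc1ccccc1)[C@H]1CCC[C@H]2[C@H]3[C@H](C)[C@@H](O[Si](C)(C)C)[C@@]4(OC(=O)C(C)=C4OC)[C@]3(O[Si](CC)(CC)CC)CCCN12 | intermediate
24 | C3-O-benzyl ether of 11-epi-27 (11R; C11 and C13 hydroxyls free) | CC[C@@H](OCc1ccccc1)[C@H]1CCC[C@H]2[C@H]3[C@H](C)[C@@H](O)[C@@]4(OC(=O)C(C)=C4OC)[C@]3(O)CCCN12 | intermediate
25 | C3-O-benzyl ether of 11-dehydro-27 (C11 ketone, C13 hydroxyl free) | CC[C@@H](OCc1ccccc1)[C@H]1CCC[C@H]2[C@H]3[C@H](C)C(=O)[C@@]4(OC(=O)C(C)=C4OC)[C@]3(O)CCCN12 | intermediate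
26 | C3-O-benzyl ether of 27 | CC[C@@H](OCc1ccccc1)[C@H]1CCC[C@H]2[C@H]3[C@H](C)[C@H](O)[C@@]4(OC(=O)C(C)=C4OC)[C@]3(O)CCCN12 | intermediate
27 | CNP0267781.1 (3R,4R,8S,9R,10S,11S,12R,13S in the numbering above) | CC[C@@H](O)[C@H]1CCC[C@H]2[C@H]3[C@H](C)[C@H](O)[C@@]4(OC(=O)C(C)=C4OC)[C@]3(O)CCCN12 | target

**Step count and risks**

Total step count: 17. Longest linear sequence: 17 steps (1 → 27).

Steps most likely to fail:

Step 13. The silyl triflate may enolise the α-branched aldehyde as well as the butenolide, with loss of the C10 configuration, or the kinetic closure may show poor face selectivity at C12. Fallback, starting from 21: oxidation of the aldehyde (NaClO2, NaH2PO4, 2-methylbut-2-ene) should give the carboxylic acid F1, and Me3SiCHN2 its methyl ester F2. LiN(SiMe3)2 then deprotonates only the butenolide, and a Dieckmann-type C-acylation at C12 closes ring C at the ketone oxidation level to the silyl-protected spiro ketone F3. This closure is reversible by retro-Claisen opening, so C12 can settle under thermodynamic rather than kinetic control. HF·pyridine removes the silyl group and the route is rejoined at 25.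

Step 11. The basic dienolate may enolise the hindered, α-branched ketone instead of adding, or the addition may reverse before the silyl trap takes hold. Fallback, starting from 18: Et3SiOTf/Et3N should give 4-methoxy-3-methyl-2-(triethylsilyloxy)furan F4. A vinylogous Mukaiyama addition of F4 to ketone 17, promoted by Et3SiOTf, is non-basic and transfers the silyl group to O13 as the C–C bond forms, so it should lead directly back to 20.

Step 7. Diastereoselectivity may be low if the sulfinyl-controlled imine face and the methyl-controlled enolate face cannot be combined in one closed transition state, or the enolisable imine may self-condense. Fallback, starting from 7 and 10: aldol addition of the lithium enolate of 10 to aldehyde 7 gives the β-hydroxy lactone F5 (mixture at C8), and Dess–Martin oxidation the β-keto lactone F6. Condensation with 8 (Ti(OEt)4) gives the N-sulfinyl enamino lactone F7. Hydride reduction (NaBH4 or LiBH(sBu)3, which give opposite senses at C8 with N-sulfinyl ketimines) sets C8 by the sulfinyl group, while the acidic C9 settles trans to the lactone methyl. The product is 11.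

Further compounds
F1 | step 13 | carboxylic acid from 21: (2S)-2-[ring B substituent as in 21]propanoic acid (C11 acid, C13 OSiEt3, both C12 epimers) | CC[C@@H](OCc1ccccc1)[C@H]1CCC[C@H]2[C@@H]([C@H](C)C(=O)O)[C@](O[Si](CC)(CC)CC)(C3OC(=O)C(C)=C3OC)CCCN12
F2 | step 13 | methyl ester of F1 | CC[C@@H](OCc1ccccc1)[C@H]1CCC[C@H]2[C@@H]([C@H](C)C(=O)OC)[C@](O[Si](CC)(CC)CC)(C3OC(=O)C(C)=C3OC)CCCN12
F3 | step 13 | C13-O-triethylsilyl ether of 25 (ring C ketone) | CC[C@@H](OCc1ccccc1)[C@H]1CCC[C@H]2[C@H]3[C@H](C)C(=O)[C@@]4(OC(=O)C(C)=C4OC)[C@]3(O[Si](CC)(CC)CC)CCCN12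
F4 | step 11 | 4-methoxy-3-methyl-2-(triethylsilyloxy)furan | CC[Si](CC)(CC)Oc1occ(OC)c1C
F5 | step 7 | (3R,4S)-3-(4-{2-[(1R)-1-(benzyloxy)propyl]-1,3-dioxolan-2-yl}-1-hydroxybutyl)-4-methyldihydrofuran-2(3H)-one (mixture at the carbinol carbon) | CC[C@@H](OCc1ccccc1)C1(OCCO1)CCCC(O)[C@H]2[C@H](C)COC2=O
F6 | step 7 | (4S)-3-(4-{2-[(1R)-1-(benzyloxy)propyl]-1,3-dioxolan-2-yl}butanoyl)-4-methyldihydrofuran-2(3H)-one | CC[C@@H](OCc1ccccc1)C1(OCCO1)CCCC(=O)C2[C@H](C)COC2=O
F7 | step 7 | N-sulfinyl enamino lactone from F6 and 8 (C8=C9 enamine, S at sulfur) | CC[C@@H](OCc1ccccc1)C1(OCCO1)CCCC(N[S@@](=O)C(C)(C)C)=C2[C@H](C)COC2=O
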